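| flask | solid substrate | reagent | remark | time |
|---|---|---|---|---|
| noon | 1.5 M | 2.25 M | the very flask that is asked about, followed so far |  |
| flask | 1.5 M | 2.25 M |  | 2.5 d |

- noon (time / h: target / %, solid substrate / %): 0.417: 7.1, 43.5; 1.33: 12.0, 31.9; 2.00: 12.2, 26.5; 3.00: 12.3, 20.7; 5.00: 13.0, 8.6

(standard deviation of a reading: 0.5 percentage points)

- a species is counted by the solid substrate in it: one side product or self-condensation product counts as two
- given per volume of solution although it is solid: solid substrate
- the analysis behind the earlier runs scatters by 0.5 percentage points, standard deviation
- reactions considered so far: solid substrate <-> dissolved substrate; dissolved substrate + reagent <-> target; dissolved substrate + target -> side product; 2 solid substrate -> self-condensation product; target <-> isomer of the product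
- at the start none of the solid substrate is in solution

- the target standing at 2.5 d, as a percentage of the solid substrate charged
- the change that raises the amount of target at 2.5 d, in percent of the solid substrate charged most ("none" if none brings more than 2 percentage points) (gamma / theta / delta / none)
- amount of target at 2.5 d, in percent of the solid substrate charged, after theta

- gamma: doubling the solubility of the solid substrate, all else as stated
- theta: doubling the dissolution coefficient of the solid substrate, all else as stated
- delta: doubling the amount of reagent, all else as stated

1. Leave this flask stirring as it is until you come back. At 5.00 h the noon readings gave 8.6% solid substrate and 13.0% target.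

2. Target stood nearly level from 1.33 h, so I treated target and dissolved substrate as keeping a fixed ratio (a pre-equilibrium), with target at Tp = 0.185 M.

3. The solid substrate fell along a straight line at s = 0.0895 M h⁻¹. Traced back to the start, that line gave a dissolved pool, target included, of W = 0.923 M.

4. Side product takes dissolved substrate times target, and at a fixed ratio that goes as target squared. Such a loss makes the reciprocal of the target T climb steadily, at the tail constant κ = s/(Tp W) = 0.00875 M⁻¹ min⁻¹.

5. My line reached zero solid at 6.44 h, and the climb began there from the reciprocal of Tp. By the asked time the climb is larger than that start, so I expected 1.99% target. In my reckoning faster dissolving moves the start, not the climb, so I saw no use in it.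

6. The forecast said 2.2%, 2.2% after theta, and best none, a little above my figure: “This late-time value forgets its starting point”.

The flask gave 3.03%, 3.03% after theta, and best none; delta brought 1.4 percentage points.

    solid substrate ⇌ dissolved substrate, rate k1*(cs1 - [dissolved substrate]) while solid is left; crystals form when [dissolved substrate] > cs1 (solubility = 0.720 M, k = 0.210 min⁻¹)
    dissolved substrate + reagent ⇌ target (K = 0.160 M⁻¹, k = 0.00470 M⁻¹ min⁻¹)
    dissolved substrate + target → side product (k = 0.00370 M⁻¹ min⁻¹)
    2 solid substrate → self-condensation product (k = 7.40 × 10⁻⁴ M⁻¹ min⁻¹)
    target ⇌ isomer of the product (K = 2.60, k = 0.00190 min⁻¹)

The same κ, on the neighbour flask with 0.38 M of solid substrate and a start at the share Tp/W of its charge, gives 5.89% target, against the 7.69% that flask holds, so it reads low there as it did here. On this flask, the largest single effect on target, though not the main reason for its low level, is the return of target to dissolved substrate and reagent. With that return taken away, the same run of this flask ended at 17.1% target instead of 3.03%.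

The data are simulated for substances that don't exist; scatter was added.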